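Readings and results are calculated for an exercise; scatter was added.

Each electrophile that reacts gives one target and uses one nucleophile, so in these flasks the electrophile lost and the nucleophile turned into target stay equal in amount however long they run.

| setting | dawn | winter | alpha | gamma | eta |
|---|---|---|---|---|---|
| electrophile | 13 mM | 20 mM | 20 mM | 20 mM | 20 mM |
| nucleophile | 30 mM | 15 mM | 30.0 mM | 30.0 mM | 30.0 mM |
| free base | 40 mM | 40 mM | 40.0 mM | 60.0 mM | 90.0 mM |
| remark | run made earlier | run made earlier |  |  |  |
| time |  |  | 3.0 h | 3.0 h | 3.0 h |

* part of the electrophile that has reacted at the end, alpha
* part of the electrophile that has reacted at the end, gamma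
* part of the electrophile that has reacted at the end, eta
* what raising the concentration of free base from its lowest to its highest value here does to the part of the electrophile that has reacted (changes below 5 percentage points count as none) (it falls / it rises / no change)

- dawn (time / min: electrophile / %, target / %): 10.0: 95, 4; 20.0: 96, 10; 30.0: 89, 10; 40.0: 83, 12; 50.0: 86, 11; 60.0: 86, 16
- winter (time / min: electrophile / %, target / %): 4.00: 97, 2; 12.0: 98, 0; 20.0: 100, 2; 30.0: 96, 8; 50.0: 90, 7; 60.0: 91, 8

(each reading ± 2 percentage points)

Read the last row of each table. The target column and the electrophile lost tell nearly the same story, so you can average them. The fraction reacted is 15.0 % in dawn and 8.50 % in winter. Winter has half the nucleophile of dawn, and its fraction reacted is smaller.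

Now take the ratio of nucleophile to electrophile still there and divide it by the same ratio at the start. If the rate follows the product of the two, the natural logarithm of this quotient runs straight with time. Its slope is one constant times the nucleophile charge minus the electrophile charge, so the line goes up in dawn and down in winter. Dawn gives that constant as 0.0934 L mol⁻¹ min⁻¹ and winter as 0.105 L mol⁻¹ min⁻¹. My reading of their mean is the pair constant, the second-order rate constant, 0.0991 L mol⁻¹ min⁻¹.

In alpha the electrophile is the limiting reagent. Over 3.0 h the ratio grows by a factor 1.20, and the fraction reacted that gives this growth is 37.0 %.

No run changes the free base, so what follows is a guess. Suppose each reaction sets free one acid. Alpha then holds twice as much free base as the electrophile charge could ever need, so I take the acid as caught at once and the nucleophile as unbound. My reckoning therefore gives the same fraction in gamma and eta.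

The forecast differs from mine. It gives 37 %, 44 % and 52 %, so it rises, on the ground that “Free base probably helps by deprotonating the nucleophile or scavenging acid”.

The flasks give 39.4 %, 39.4 % and 39.4 %: no change.

    electrophile + nucleophile → acid set free + target (k = 0.109 L mol⁻¹ min⁻¹)
    acid set free + free base ⇌ salt of the base, settled at all times (K = 2.50 × 10⁵ L mol⁻¹)
    nucleophile + acid set free ⇌ protonated nucleophile, settled at all times (K = 2780 L mol⁻¹)

The forecast and the flasks part over free base: the shift from alpha to eta is 0.022 percentage points, and the forecast for eta stands 13 points too high. Now carry the pair constant to the neighbouring flask, which is alpha left until 8.0 h. The ratio grows by a factor 1.61, which gives 64.6 % reacted, and the neighbouring flask gives 67.3 %. In the neighbouring flask the reaction has used 44.8 % of the nucleophile charge, protonated nucleophile stands at 0.0917 mM, and 54.9 % of that charge stands unbound.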